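## Structural features

Compound 15 is a 2,3,4-trisubstituted oxolane. Its ring atoms are numbered here O1, C2 (3,4,5-trimethoxyphenyl), C3 (CH2OH), C4 (3,4,5-trimethoxybenzoyl) and C5 (H2), whatever locants the systematic names use. The three stereocentres are contiguous (C2 S, C3 S, C4 R): the aryl group and CH2OH are cis, and CH2OH and the aroyl group are trans. C2–O1 is a benzylic ether of an electron-rich arene, so acid can ionise it and epimerise C2. C4–H is α to an aryl ketone and epimerisable, C5–O1 is β to that ketone (possible retro-oxa-Michael opening), and a cis C3/C4 arrangement would let the CH2OH close onto the ketone as a bicyclic hemiketal. The real difficulty is the C2/C3 cis relationship, which is not the thermodynamic one and must be set kinetically; C4 is the one centre that equilibration sets correctly. The two identical aryl rings sit on benzylic carbons of different oxidation level, so they must be introduced in different ways. The key step exploits the unit O1–C5–C4(–C(=O)–aryl)–C3: with a C3=C4 double bond, O1, C5, C4 and C3 are the hydroxyl oxygen, CH2 terminus, central carbon and substituted carbon of an α-allenol, and the aroyl group on C4 can come from CO and an arylboron reagent.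

## Logic of the disconnections

15 ⇒ 14. The primary O–H is replaced by an O–Si bond. A free hydroxyl would capture the acylpalladium of the key step as a lactone and could engage the ketone while C4 is equilibrated. A tert-butyldiphenylsilyl (TBDPS) ether is chosen over the dimethyl analogue because PdCl2(MeCN)2 can itself cleave the more labile silyl ethers. Nothing is gained in skeleton; the gain is that the earlier steps become viable. The forward cleavage must use buffered fluoride, so that C4 is not epimerised and C2–O1 is not ionised.

14 ⇒ 11 (through 13 and 12). The C3–H and C4–H bonds are removed, giving the C3=C4 enone. Only C2 is then stereogenic, and it sits next to C3 where it can direct the reduction. Three stereocentres become one. The forward step must deliver hydride to C3 on the face away from the C2 aryl group, leave the ketone untouched, and then let C4 settle trans (13 to 14).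

11 ⇒ 8 + 9 + 10. Three bonds are cut: O1–C5, C4–C(=O) and C(=O)–aryl. The ring, the ketone carbon and the second arene fall apart into an acyclic allenol with one stereocentre, a one-carbon unit and a catalogue boronic acid. The forward step must cyclise before the arylboron reagent reaches the metal, insert 9 faster than it arylates or protonates C4, and leave the C2 carbinol un-ionised.

8 ⇒ 5 + 6. The C2–C3 bond is cut and C2 is the stereocentre made. Both partners are achiral, and catalyst control replaces a resolution that would discard half the material. The forward addition must go through the alkyne carbon γ to boron, so that the allene and not the homopropargylic isomer forms, and on the Si face of the aldehyde.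

5 ⇒ 1 + 2. The bond between the alkyne terminus and the boron-bearing CH2 is cut, giving two catalogue compounds. The alkynyl group must migrate from boron to carbon with loss of iodide rather than dissociate, so that boron ends on the propargylic carbon.

## Other disconnections considered

Alternative 1: The cut removes C2–C3 and C4–C5 and traces the ring to the aryl acetal A1, a 4-(Z-alkenyl)-2-aryl-1,3-dioxolane made from 6 and a chiral-pool pentenetriol.
- Forward key step: SnCl4 opens the acetal at the allylic oxygen to an aryl oxocarbenium ion. The alkene attacks through a chair with the aryl group equatorial and the Z-CH2OSi group axial, which makes C2/C3 cis. A pinacol shift of C5 to cationic C4 contracts the six-membered ring and releases the former carbinol carbon as a formyl group, giving all-cis A2. If the Lewis-acid-bound oxygen sits equatorial in that chair, the 4R acetal A1 should be the one that leads to A2.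
- In favour: two C–C bonds, the ring and all three ring stereocentres form in one operation, from one chiral-pool centre, without CO or a noble metal. On stereocentres made per step it is better than the chosen plan, whose key step makes none. It is also better on precedent, since the cascade type is well studied and the chosen key step is not.
- Against, here: the alkene is 1,2-disubstituted and carries an allylic silyloxy group, so it is a weak π-nucleophile and would generate a secondary, inductively destabilised cation. The trimethoxyphenyl-stabilised oxocarbenium ion is a correspondingly weak electrophile. Under SnCl4 the benzylic C2–O1 bond of A2 could re-ionise and drift to the 2,3-trans series.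
- Comparison: A2 has C2/C3 right but C4 cis, and it lacks one aryl group and one oxidation level. Epimerisation, aryl Grignard addition, oxidation and desilylation would follow. With the Z-olefination and acetal exchange in front, this comes to about nine steps against five. The chosen 11 already holds every carbon at the final oxidation level.

Alternative 2: The cut is O1–C2 (with C2–H), opening the ring to the γ-hydroxy diketone A4, the enzymatic mono-acetate of the meso diol A3.
- Forward key step: the free CH2OH adds to the far ketone, BF3·OEt2 ionises the hemiketal, and Et3SiH reduces the cyclic oxocarbenium ion from the face opposite the C3 substituent, giving A5. Deacetylation of A5 would give 15.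
- In favour: both aroyl groups are present from the start. The meso configuration translates directly into C3/C4 trans, which is equal or better than the chosen plan at C4 because no equilibration is needed. Desymmetrising a meso diol can in principle use all the material, equal to the catalytic allenylboration. Only one step follows the key step (better than two), and reductive etherification is better precedented than the chosen key step.
- Against, here: A3 and A4 are β-hydroxy or β-acetoxy ketones on both sides with acidic α-hydrogens. Epimerisation out of the meso series, E1cB loss of acetate or water, and retro-aldol loss of formaldehyde all threaten them. A 1,4-diketone under BF3·OEt2 can also undergo Paal–Knorr-type cyclodehydration. C2, the most labile centre, is set last, by substrate-controlled hydride delivery to a flat aryl-stabilised cation. Diastereomerically pure A3 is itself a multi-step problem.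
- Comparison: the chosen plan sets C2 first under catalyst control and C3 on a strongly biased ring face. Total step count would probably be similar (six or seven against five).

Alternative 3: The cut is C2–C3 and O1–C5, tracing the ring to the lactone A7, formed from the enal A6 and 6.
- Forward key step: a chiral triazolium carbene adds to A6. The β-carbon of the resulting homoenolate attacks 6, and the new alkoxide acylates itself on the acyl azolium, closing the cis lactone A7.
- In favour: two achiral aldehydes give the ring, the C2–C3 bond and both C2 and C3, with the required cis relationship, in one metal-free step without CO. It is better than the chosen plan in stereocentres per step, and equal in convergence, since it uses the same aldehyde 6.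
- Against, here: in the homoenolate of A6 the silyloxy group sits β to the nucleophilic carbon and can be expelled, diverting the catalyst into an eliminated, carbene-bound dienolate. Aliphatic β-substituted enals and electron-rich aryl aldehydes are the less favourable partners for high enantio- and cis-selectivity in the intermolecular annulation.
- Comparison: A7 has the oxidation pattern inverted. C5 is a carbonyl that must become CH2, and C4 is a CH2 that must receive the aroyl group. That needs an aldol with 6 trans to CH2OSi, protection, lactone-to-lactol reduction, deoxygenation with Et3SiH/BF3·OEt2 (which threatens C2–O1), reoxidation and desilylation. That is five or six steps after the key step against two, and seven or eight in all against five.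

Key step: step 3

Assumption: 1 is taken as a catalogue compound (otherwise one silylation of prop-2-yn-1-ol), and the (S)-acid is taken to give Si-face addition in step 2 by analogy with allylboration. The R descriptor at the carbinol carbon of 8 and 11 and the S descriptor at C2 of 14 and 15 are the same spatial arrangement (the CIP ranking changes on reduction), so no structure needed correction.

## Route

Step 1
Reactants: 1 tert-butyl(diphenyl)(prop-2-yn-1-yloxy)silane; 2 2-(iodomethyl)-4,4,5,5-tetramethyl-1,3,2-dioxaborolane
Product: 5 tert-butyl(diphenyl){[4-(4,4,5,5-tetramethyl-1,3,2-dioxaborolan-2-yl)but-2-yn-1-yl]oxy}silane, via lithium acetylide 3 (not isolated), via alkynyl borate 4 (not isolated)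
Conditions: n-BuLi, THF, −78 °C; then 2, −78 °C → rt
Reagents that add atoms: none
Why: Matteson homologation: the acetylide 3 adds to boron of 2 and, in the borate 4, the alkynyl group migrates to the CH2 carbon with loss of iodide; direct SN2 attack at CH2I would give the same product. Boron therefore ends on the propargylic carbon, which is the isomer needed for an SE2' allenylation.

Step 2
Reactants: 5 tert-butyl(diphenyl){[4-(4,4,5,5-tetramethyl-1,3,2-dioxaborolan-2-yl)but-2-yn-1-yl]oxy}silane; 6 3,4,5-trimethoxybenzaldehyde
Product: 8 (1R)-2-{[tert-butyl(diphenyl)silyl]oxymethyl}-1-(3,4,5-trimethoxyphenyl)buta-2,3-dien-1-ol, via O-boryl ether 7 (not isolated)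
Conditions: (S)-TRIP (10 mol%), 4 Å MS, toluene, −30 → 0 °C; then aq. NaHCO3
Reagents that add atoms: none
Why: Chiral phosphoric acid-catalysed allenylboration: the aldehyde binds boron, the acid [(S)-3,3'-bis(2,4,6-triisopropylphenyl)-1,1'-binaphthyl-2,2'-diyl hydrogen phosphate] hydrogen-bonds to a boronate oxygen and the formyl hydrogen, and the alkyne carbon γ to boron attacks through a six-membered SE2' transition state, giving the allene as its O-boryl ether 7, hydrolysed on work-up. The (S)-acid is expected to expose the Si face of 6, which corresponds to R at C2; the (R)-acid would be used if the sense proved opposite.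

Step 3
Reactants: 8 (1R)-2-{[tert-butyl(diphenyl)silyl]oxymethyl}-1-(3,4,5-trimethoxyphenyl)buta-2,3-dien-1-ol; 9 carbon monoxide; 10 (3,4,5-trimethoxyphenyl)boronic acid
Product: 11 [(5R)-4-{[tert-butyl(diphenyl)silyl]oxymethyl}-5-(3,4,5-trimethoxyphenyl)-2,5-dihydrofuran-3-yl](3,4,5-trimethoxyphenyl)methanone
Conditions: PdCl2(MeCN)2 (10 mol%), 1,4-benzoquinone (1.5 equiv), NaOAc (1 equiv), CO (3 bar), THF, H2O (2 equiv), 25 °C, slow addition of 10
Reagents that add atoms: none
Why: Proposed new method: electrophilic PdCl2(MeCN)2 should bind the terminal C4=C5 bond of 8 and the C2 hydroxyl should add anti to the metal at the CH2 terminus (O1–C5), leaving a σ-vinylpalladium chloride at C4; CO then inserts (C4–C=O), the acylpalladium takes the aryl group from 10 with acetate assistance, and reductive elimination forms the C(=O)–aryl bond and zerovalent palladium, which 1,4-benzoquinone returns to the divalent state. The closest known reaction types are the PdCl2-catalysed cyclisation–coupling of 2,3-allenols to 3-substituted 2,5-dihydrofurans and the oxidative carbonylative Suzuki–Miyaura ketone synthesis; merging them on one vinylpalladium intermediate is the untested part. The one ring closed is the 2,5-dihydrofuran, by a 5-endo-trig attack of oxygen that the orthogonal π bonds of an allene permit. No stereocentre is created: C2 takes no part in the bonding changes and should keep its configuration as long as the acetate buffer prevents ionisation of this benzylic, allenylic carbinol. Oxypalladation must precede transmetalation, because an aroylpalladium formed first would add across the allene to a π-allyl complex that closes to vinyl oxiranes; slow addition of 10 to a chloride-rich catalyst should keep arylpalladium species scarce. CO insertion must outrun direct aryl transfer and protodepalladation at C4, which CO pressure and the buffer should secure. The substrate fixes the regiochemistry, since the CH2OSi-bearing allene carbon is blocked and only the unsubstituted CH2 is open to oxygen, and the TBDPS ether keeps the primary oxygen from trapping the acylpalladium as a lactone.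

Step 4
Reactants: 11 [(5R)-4-{[tert-butyl(diphenyl)silyl]oxymethyl}-5-(3,4,5-trimethoxyphenyl)-2,5-dihydrofuran-3-yl](3,4,5-trimethoxyphenyl)methanone
Product: 14 [(3R,4S,5S)-4-{[tert-butyl(diphenyl)silyl]oxymethyl}-5-(3,4,5-trimethoxyphenyl)oxolan-3-yl](3,4,5-trimethoxyphenyl)methanone, via silyl enol ether 12 (not isolated), via all-cis ketone 13 (not isolated)
Conditions: [(Ph3P)CuH]6 (5 mol%), PhMe2SiH (1.5 equiv), toluene, rt; then K2CO3, MeOH, rt
Reagents that add atoms: none
Why: CuH-catalysed conjugate reduction (1,4-hydrosilylation): the bulky phosphine-ligated hydride should add to C3 on the face away from the C2 aryl group, which places CH2OSi cis to the aryl, and the enolate is held as silyl enol ether 12, which shields the ketone from over-reduction. Methanolysis should protonate C4 from the open face to the all-cis ketone 13, and reversible enolisation with K2CO3 then moves the aroyl group trans to CH2OSi (14), relieving the three-fold cis crowding. Ring opening by β-alkoxide loss is disfavoured because the C5–O1 bond lies orthogonal to the enolate π system.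

Step 5
Reactants: 14 [(3R,4S,5S)-4-{[tert-butyl(diphenyl)silyl]oxymethyl}-5-(3,4,5-trimethoxyphenyl)oxolan-3-yl](3,4,5-trimethoxyphenyl)methanone
Product: 15 [(3R,4S,5S)-4-(hydroxymethyl)-5-(3,4,5-trimethoxyphenyl)oxolan-3-yl](3,4,5-trimethoxyphenyl)methanone
Conditions: TBAF, AcOH, THF, 0 °C → rt
Reagents that add atoms: none
Why: Fluoride desilylation; the acetic acid buffer avoids enolate chemistry at C4 and opening of the β-alkoxy ketone, and no strong acid is present to ionise C2–O1. With the aroyl group trans to CH2OH a hemiketal would need a trans-fused bicycle, so 15 should be isolated as the open hydroxy ketone.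

## Compound list

1 | tert-butyl(diphenyl)(prop-2-yn-1-yloxy)silane | C#CCO[Si](c1ccccc1)(c1ccccc1)C(C)(C)C | starting material
2 | 2-(iodomethyl)-4,4,5,5-tetramethyl-1,3,2-dioxaborolane | ICB1OC(C)(C)C(C)(C)O1 | starting material
3 | lithium 3-{[tert-butyl(diphenyl)silyl]oxy}prop-1-yn-1-ide | [Li+].[C-]#CCO[Si](c1ccccc1)(c1ccccc1)C(C)(C)C | intermediate
4 | lithium (3-{[tert-butyl(diphenyl)silyl]oxy}prop-1-yn-1-yl)(iodomethyl)(2,3-dimethylbutane-2,3-diolato)borate | [Li+].IC[B-]1(C#CCO[Si](c2ccccc2)(c2ccccc2)C(C)(C)C)OC(C)(C)C(C)(C)O1 | intermediate
5 | tert-butyl(diphenyl){[4-(4,4,5,5-tetramethyl-1,3,2-dioxaborolan-2-yl)but-2-yn-1-yl]oxy}silane | CC1(C)OB(CC#CCO[Si](c2ccccc2)(c2ccccc2)C(C)(C)C)OC1(C)C | intermediate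
6 | 3,4,5-trimethoxybenzaldehyde | COc1cc(C=O)cc(OC)c1OC | starting material
7 | 2-{[(1R)-2-{[tert-butyl(diphenyl)silyl]oxymethyl}-1-(3,4,5-trimethoxyphenyl)buta-2,3-dien-1-yl]oxy}-4,4,5,5-tetramethyl-1,3,2-dioxaborolane | C=C=C(CO[Si](c1ccccc1)(c1ccccc1)C(C)(C)C)[C@@H](c1cc(OC)c(OC)c(OC)c1)OB1OC(C)(C)C(C)(C)O1 | intermediate
8 | (1R)-2-{[tert-butyl(diphenyl)silyl]oxymethyl}-1-(3,4,5-trimethoxyphenyl)buta-2,3-dien-1-ol | C=C=C(CO[Si](c1ccccc1)(c1ccccc1)C(C)(C)C)[C@@H](c1cc(OC)c(OC)c(OC)c1)O | intermediate
9 | carbon monoxide | [C-]#[O+] | starting material
10 | (3,4,5-trimethoxyphenyl)boronic acid | COc1cc(B(O)O)cc(OC)c1OC | starting material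
11 | [(5R)-4-{[tert-butyl(diphenyl)silyl]oxymethyl}-5-(3,4,5-trimethoxyphenyl)-2,5-dihydrofuran-3-yl](3,4,5-trimethoxyphenyl)methanone | O=C(c1cc(OC)c(OC)c(OC)c1)C1=C(CO[Si](c2ccccc2)(c2ccccc2)C(C)(C)C)[C@@H](c2cc(OC)c(OC)c(OC)c2)OC1 | intermediate
12 | tert-butyl{[(2S,3S)-4-{[dimethyl(phenyl)silyl]oxy(3,4,5-trimethoxyphenyl)methylidene}-2-(3,4,5-trimethoxyphenyl)oxolan-3-yl]methoxy}diphenylsilane (enol ether geometry not defined) | C[Si](C)(c1ccccc1)OC(c1cc(OC)c(OC)c(OC)c1)=C1CO[C@H](c2cc(OC)c(OC)c(OC)c2)[C@@H]1CO[Si](c1ccccc1)(c1ccccc1)C(C)(C)C | intermediate
13 | [(3S,4S,5S)-4-{[tert-butyl(diphenyl)silyl]oxymethyl}-5-(3,4,5-trimethoxyphenyl)oxolan-3-yl](3,4,5-trimethoxyphenyl)methanone (all-cis C4 epimer of 14) | O=C(c1cc(OC)c(OC)c(OC)c1)[C@@H]1CO[C@H](c2cc(OC)c(OC)c(OC)c2)[C@@H]1CO[Si](c1ccccc1)(c1ccccc1)C(C)(C)C | intermediate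
14 | [(3R,4S,5S)-4-{[tert-butyl(diphenyl)silyl]oxymethyl}-5-(3,4,5-trimethoxyphenyl)oxolan-3-yl](3,4,5-trimethoxyphenyl)methanone | O=C(c1cc(OC)c(OC)c(OC)c1)[C@H]1CO[C@H](c2cc(OC)c(OC)c(OC)c2)[C@@H]1CO[Si](c1ccccc1)(c1ccccc1)C(C)(C)C | intermediate
15 | [(3R,4S,5S)-4-(hydroxymethyl)-5-(3,4,5-trimethoxyphenyl)oxolan-3-yl](3,4,5-trimethoxyphenyl)methanone | COc1cc(C(=O)[C@H]2CO[C@H](c3cc(OC)c(OC)c(OC)c3)[C@@H]2CO)cc(OC)c1OC | target

## Step count and least certain steps

Total step count: 5. Longest linear sequence: 5 steps (1 → 5 → 8 → 11 → 14 → 15).

Step 3 (key step, proposed new method). The most likely failures are: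
- transmetalation of 10 before oxypalladation, leading to carbonylative homocoupling of the boronic acid or to aroylpalladation of the allene and closure on the wrong carbon;
- direct aryl transfer without CO insertion, or protodepalladation at C4;
- acid-induced ionisation of the carbinol with loss of configuration at C2;
- reduction of the catalyst by CO before turnover.

All of these stem from four components competing for one metal centre. The fallback uses known chemistry, sets out from 8 and comes back at 11. Compound 8 is treated with N-iodosuccinimide in CH2Cl2 at 0 °C, an electrophilic 5-endo iodoetherification of a 2,3-allenol. This should give the vinyl iodide tert-butyl{[(2R)-4-iodo-2-(3,4,5-trimethoxyphenyl)-2,5-dihydrofuran-3-yl]methoxy}diphenylsilane F1. F1 is then coupled with 10 under CO (PdCl2(dppf), K2CO3, anisole, 80 °C). This is a carbonylative Suzuki–Miyaura coupling that starts by oxidative addition of zerovalent palladium, and it gives 11.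

Step 4. The tetrasubstituted enone may react sluggishly, the facial discrimination at C3 may be incomplete, or the enolate may open the ring by β-alkoxide elimination. All three follow from the crowding at C3 and from the β-oxygen at C5. The fallback sets out from 11 and comes back at 13. Homogeneous hydrogenation with [Ir(cod)(PCy3)(py)]PF6 under H2 in CH2Cl2 should add both hydrogens syn to the face away from the aryl group and give 13 directly. Compound 13 is then equilibrated to 14 with K2CO3 in MeOH as in step 4. This fallback makes no compound outside the list (F0).

Step 2. Enantioface discrimination may be insufficient with the CH2OSi substituent on the alkyne, or an uncatalysed racemic addition may compete, because the aldehyde is only moderately electrophilic. The fallback sets out from 5 and 6 and comes back at 8. Addition catalysed by achiral diphenyl phosphate in toluene gives racemic 2-{[tert-butyl(diphenyl)silyl]oxymethyl}-1-(3,4,5-trimethoxyphenyl)buta-2,3-dien-1-ol F2. Kinetic resolution with Burkholderia cepacia lipase and vinyl acetate follows. On the usual size model, with the aryl ring in the large pocket, the lipase is expected to acetylate the S enantiomer to (1S)-2-{[tert-butyl(diphenyl)silyl]oxymethyl}-1-(3,4,5-trimethoxyphenyl)buta-2,3-dien-1-yl acetate F3 and leave 8. The price is half of the material.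

Step 1. The alkynyl borate may revert to its components instead of rearranging, or the propargylic boronate may suffer protodeboronation on purification; alkynyl groups migrate reluctantly and leave boron easily. The fallback sets out from 1 (through 3) and 6 and comes back at 8. Acetylide 3 is quenched with paraformaldehyde to give 4-{[tert-butyl(diphenyl)silyl]oxy}but-2-yn-1-ol F4. An Appel reaction (PPh3, CBr4) gives (4-bromobut-2-yn-1-yloxy)(tert-butyl)diphenylsilane F5. A Barbier allenylation of 6 with F5 and In powder in THF–H2O gives the racemic allenol F2, which is resolved as under step 2 to 8.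

## Further compounds

F1 | step 3 | tert-butyl{[(2R)-4-iodo-2-(3,4,5-trimethoxyphenyl)-2,5-dihydrofuran-3-yl]methoxy}diphenylsilane | IC1=C(CO[Si](c2ccccc2)(c2ccccc2)C(C)(C)C)[C@@H](c2cc(OC)c(OC)c(OC)c2)OC1
F0 | step 4 | none | none
F2 | step 2 | racemic 2-{[tert-butyl(diphenyl)silyl]oxymethyl}-1-(3,4,5-trimethoxyphenyl)buta-2,3-dien-1-ol | C=C=C(CO[Si](c1ccccc1)(c1ccccc1)C(C)(C)C)C(c1cc(OC)c(OC)c(OC)c1)O
F3 | step 2 | (1S)-2-{[tert-butyl(diphenyl)silyl]oxymethyl}-1-(3,4,5-trimethoxyphenyl)buta-2,3-dien-1-yl acetate | C=C=C(CO[Si](c1ccccc1)(c1ccccc1)C(C)(C)C)[C@H](c1cc(OC)c(OC)c(OC)c1)OC(C)=O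
F4 | step 1 | 4-{[tert-butyl(diphenyl)silyl]oxy}but-2-yn-1-ol | OCC#CCO[Si](c1ccccc1)(c1ccccc1)C(C)(C)C
F5 | step 1 | (4-bromobut-2-yn-1-yloxy)(tert-butyl)diphenylsilane | BrCC#CCO[Si](c1ccccc1)(c1ccccc1)C(C)(C)C
A1 | alternative 1 | (4R)-4-[(1Z)-3-{[tert-butyl(diphenyl)silyl]oxy}prop-1-en-1-yl]-2-(3,4,5-trimethoxyphenyl)-1,3-dioxolane (acetal carbon as epimer mixture) | COc1cc(C2OC[C@@H](/C=C\CO[Si](c3ccccc3)(c3ccccc3)C(C)(C)C)O2)cc(OC)c1OC
A2 | alternative 1 | (3S,4S,5S)-4-{[tert-butyl(diphenyl)silyl]oxymethyl}-5-(3,4,5-trimethoxyphenyl)oxolane-3-carbaldehyde | O=C[C@@H]1CO[C@H](c2cc(OC)c(OC)c(OC)c2)[C@@H]1CO[Si](c1ccccc1)(c1ccccc1)C(C)(C)C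
A3 | alternative 2 | meso-(2R,3S)-2,3-bis(hydroxymethyl)-1,4-bis(3,4,5-trimethoxyphenyl)butane-1,4-dione | O=C(c1cc(OC)c(OC)c(OC)c1)[C@H]([C@@H](CO)C(=O)c1cc(OC)c(OC)c(OC)c1)CO
A4 | alternative 2 | (2S,3R)-3-(hydroxymethyl)-4-oxo-2-(3,4,5-trimethoxybenzoyl)-4-(3,4,5-trimethoxyphenyl)butyl acetate | O=C(c1cc(OC)c(OC)c(OC)c1)[C@H]([C@@H](COC(C)=O)C(=O)c1cc(OC)c(OC)c(OC)c1)CO
A5 | alternative 2 | [(2S,3S,4R)-4-(3,4,5-trimethoxybenzoyl)-2-(3,4,5-trimethoxyphenyl)oxolan-3-yl]methyl acetate | O=C(c1cc(OC)c(OC)c(OC)c1)[C@H]1CO[C@H](c2cc(OC)c(OC)c(OC)c2)[C@@H]1COC(C)=O
A6 | alternative 3 | (2E)-4-{[tert-butyl(dimethyl)silyl]oxy}but-2-enal | O=C/C=C/CO[Si](C)(C)C(C)(C)C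
A7 | alternative 3 | (4S,5S)-4-{[tert-butyl(dimethyl)silyl]oxymethyl}-5-(3,4,5-trimethoxyphenyl)oxolan-2-one | C1C(=O)O[C@H](c2cc(OC)c(OC)c(OC)c2)[C@@H]1CO[Si](C)(C)C(C)(C)C
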